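**Plan**

- Ring numbering: O1, C2 (OMe), C3 (Et), C4 (C=O), C5 (Me), C6 (side chain). The retrosynthesis cuts, in this order, the acetate C–O bond, the O–CH3 bond at C2, the lactone bond O1–C2, the C5–C6 bond, and last the C8'–C9' bond of the side chain next to the carbinol carbon C10'.
- Enabling feature: ring atoms C2–C6, with oxygen on C2 and C4 and alkyl branches on C3 and C5, are a triketide. C5–C6 is therefore a Claisen bond between the γ-carbon of methyl 2-ethyl-3-oxopentanoate and the carboxyl carbon of an 11-oxygenated dodecanoic acid.
- Forward: the C12 acyl fragment is built first and joined as its Weinreb amide to the keto ester dianion, giving the open chain with no ring. The only ring then closes by lactonisation (O1–C2), followed by O-methylation at the C2 oxygen, desilylation and acetylation.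
- Stereochemistry: the single S carbinol center comes from (S)-propylene oxide, opened at its CH2 group. No later step breaks a bond at that carbon.

Key step: step 7

Remark: keto esters 2 and 15 are carried as mixtures of epimers and keto–enol tautomers at their enolisable carbons; these carbons become sp2 in the pyranone, so no control is needed there.

**Route**

Step 1
Reactants: 1 methyl 3-oxopentanoate
Product: 2 methyl 2-ethyl-3-oxopentanoate (racemic)
Conditions: EtI (1.1 equiv), K2CO3, acetone, reflux
Reagents that add atoms: iodoethane, CCI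
Why: C-alkylation of a β-keto ester enolate with a primary iodide; the monoalkylated product is less acidic and more hindered, which should hold back a second ethylation.

Step 2
Reactants: 3 10-bromodec-1-ene; 4 (S)-propylene oxide
Product: 6 (S)-tridec-12-en-2-ol, via dec-9-enylmagnesium bromide 5 (not isolated)
Conditions: Mg, THF, rt → 40 °C; then CuI (10 mol%), 4, THF, −30 → 0 °C; sat. aq. NH4Cl
Reagents that add atoms: none
Why: Copper-catalysed Grignard opening of a terminal epoxide by SN2 attack at the unsubstituted CH2; the C–O bond at the stereocenter is not touched, so the S configuration of 4 is carried over unchanged.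

Step 3
Reactants: 6 (S)-tridec-12-en-2-ol
Product: 7 tert-butyldimethyl[(2S)-tridec-12-en-2-yloxy]silane
Conditions: TBSCl, imidazole, DMF, rt
Reagents that add atoms: tert-butyldimethylsilyl chloride, CC(C)(C)[Si](C)(C)Cl
Why: Standard silylation of a secondary alcohol; a silyl ether is chosen over the final acetate so that the dianion of step 7 meets only one acylating carbonyl.

Step 4
Reactants: 7 tert-butyldimethyl[(2S)-tridec-12-en-2-yloxy]silane
Product: 9 (11S)-11-(tert-butyldimethylsilyloxy)dodecanal, via ozonide 8 (not isolated)
Conditions: O3, CH2Cl2, −78 °C; then PPh3, −78 °C → rt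
Reagents that add atoms: ozone, [O-][O+]=O
Why: Ozonolysis with reductive work-up cleaves the terminal alkene to the aldehyde one carbon shorter; the silyl ether and the remote stereocenter are inert to ozone and phosphine.

Step 5
Reactants: 9 (11S)-11-(tert-butyldimethylsilyloxy)dodecanal
Product: 10 (11S)-11-(tert-butyldimethylsilyloxy)dodecanoic acid
Conditions: NaClO2, NaH2PO4, 2-methylbut-2-ene, t-BuOH/H2O, rt
Reagents that add atoms: sodium chlorite, [Na+].[O-]Cl=O
Why: Pinnick oxidation of an aliphatic aldehyde under phosphate buffer with an alkene scavenger for hypochlorite, conditions a secondary silyl ether should tolerate.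

Step 6
Reactants: 10 (11S)-11-(tert-butyldimethylsilyloxy)dodecanoic acid
Product: 12 (11S)-11-(tert-butyldimethylsilyloxy)-N-methoxy-N-methyldodecanamide, via acyl imidazole 11 (not isolated)
Conditions: 1,1'-carbonyldiimidazole (1.1 equiv), CH2Cl2, rt; then MeNHOMe·HCl (1.3 equiv), rt
Reagents that add atoms: N,O-dimethylhydroxylamine hydrochloride, CNOC.Cl
Why: Weinreb amide formation through an acyl imidazole; the imidazole released takes up the HCl, and nothing in the substrate competes for the activated acyl group.

Step 7
Reactants: 2 methyl 2-ethyl-3-oxopentanoate; 12 (11S)-11-(tert-butyldimethylsilyloxy)-N-methoxy-N-methyldodecanamide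
Product: 15 methyl (15S)-15-(tert-butyldimethylsilyloxy)-2-ethyl-4-methyl-3,5-dioxohexadecanoate, via dilithium dianion 13 (not isolated), via tetrahedral adduct 14 (not isolated)
Conditions: 2 (2.2 equiv), LiN(iPr)2 (4.4 equiv), THF, −78 → 0 °C; then 12 (1 equiv), THF, −78 → 0 °C; sat. aq. NH4Cl
Reagents that add atoms: none
Why: LiN(iPr)2 removes first the C2 proton between the two carbonyls and then a C4 proton of the propionyl end, and dianion 13 attacks the amide carbonyl of 12 through its last-formed, most basic γ-carbon, forging C4–C5 of the chain, which is C5–C6 of the later ring. The closest known reaction type is the γ-acylation of β-keto ester dianions with N-methoxy-N-methylamides, a crossed Claisen condensation that copies the last polyketide chain extension. No ring is closed; the step only delivers the open-chain triketide carrying every skeletal carbon of the target. No stereocenter of consequence is created, since C2 and C4 of 15 are enolisable and become sp2 in the pyranone, while the remote S carbinol center is not involved. The step needs γ- over α-acylation, which the far higher nucleophilicity of the γ-carbanion beside the delocalised α-enolate should secure, and single addition, which the lithium-chelated adduct 14 should secure by masking the new carbonyl until the quench, so that neither over-addition nor proton transfer from an acidic diketone to unreacted dianion can take place. The silyl ether leaves the amide as the only electrophilic carbonyl, and the excess of inexpensive 2 is meant to offset any enolisation of 12.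

Step 8
Reactants: 15 methyl (15S)-15-(tert-butyldimethylsilyloxy)-2-ethyl-4-methyl-3,5-dioxohexadecanoate
Product: 16 6-[(10S)-10-(tert-butyldimethylsilyloxy)undecyl]-3-ethyl-4-hydroxy-5-methyl-2H-pyran-2-one
Conditions: 1,8-diazabicyclo[5.4.0]undec-7-ene (DBU, 2 equiv), toluene, rt → 60 °C; then aq. citric acid
Reagents that add atoms: none
Why: Base-mediated lactonisation in which the C5 enolate oxygen attacks the ester carbonyl (6-exo-trig addition–elimination, loss of methoxide) and tautomerisation gives the 4-hydroxy-2-pyranone, removing both enolisable stereocenters.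

Step 9
Reactants: 16 6-[(10S)-10-(tert-butyldimethylsilyloxy)undecyl]-3-ethyl-4-hydroxy-5-methyl-2H-pyran-2-one
Product: 17 6-[(10S)-10-(tert-butyldimethylsilyloxy)undecyl]-3-ethyl-2-methoxy-5-methyl-4H-pyran-4-one
Conditions: MeOTf (1.2 equiv), CH2Cl2, 0 °C → rt; then sat. aq. NaHCO3
Reagents that add atoms: methyl trifluoromethanesulfonate, COS(=O)(=O)C(F)(F)F
Why: O-alkylation of the neutral hydroxypyranone by a hard methyl sulfonate at its most basic site, the C2 carbonyl oxygen, should give a 4-hydroxy-2-methoxypyrylium triflate that loses the 4-OH proton on basic work-up, leading to the 2-methoxy-4-pyranone and not to the 4-methoxy-2-pyranone.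

Step 10
Reactants: 17 6-[(10S)-10-(tert-butyldimethylsilyloxy)undecyl]-3-ethyl-2-methoxy-5-methyl-4H-pyran-4-one
Product: 18 3-ethyl-6-[(10S)-10-hydroxyundecyl]-2-methoxy-5-methyl-4H-pyran-4-one
Conditions: HF·pyridine, pyridine, THF, 0 °C → rt
Reagents that add atoms: none
Why: Fluoride-driven silyl ether cleavage at the O–Si bond, buffered with pyridine and free of water so that the methoxypyranone enol ether should not be hydrolysed; the C–O bond of the stereocenter is untouched.

Step 11
Reactants: 18 3-ethyl-6-[(10S)-10-hydroxyundecyl]-2-methoxy-5-methyl-4H-pyran-4-one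
Product: 19 (2S)-11-(5-ethyl-6-methoxy-3-methyl-4-oxo-4H-pyran-2-yl)undecan-2-yl acetate (CNP0208032.1)
Conditions: Ac2O, pyridine, 4-dimethylaminopyridine (cat.), CH2Cl2, rt
Reagents that add atoms: acetic anhydride, CC(=O)OC(C)=O
Why: Nucleophile-catalysed acylation of the secondary alcohol at oxygen, hence with retention of the S configuration; the pyranone carries no other acylable group.

**Compound list**

1 | methyl 3-oxopentanoate | CCC(=O)CC(=O)OC | starting material
2 | methyl 2-ethyl-3-oxopentanoate (racemic) | CCC(=O)C(CC)C(=O)OC | intermediate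
3 | 10-bromodec-1-ene | C=CCCCCCCCCBr | starting material
4 | (S)-propylene oxide | C[C@H]1CO1 | starting material
5 | dec-9-enylmagnesium bromide | C=CCCCCCCCC[Mg]Br | intermediate (not isolated)
6 | (S)-tridec-12-en-2-ol | C=CCCCCCCCCC[C@H](C)O | intermediate
7 | tert-butyldimethyl[(2S)-tridec-12-en-2-yloxy]silane | C=CCCCCCCCCC[C@H](C)O[Si](C)(C)C(C)(C)C | intermediate
8 | 3-[(10S)-10-(tert-butyldimethylsilyloxy)undecyl]-1,2,4-trioxolane (ozonide, epimer mixture at the ring carbon) | C1OOC(CCCCCCCCC[C@H](C)O[Si](C)(C)C(C)(C)C)O1 | intermediate (not isolated)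
9 | (11S)-11-(tert-butyldimethylsilyloxy)dodecanal | O=CCCCCCCCCC[C@H](C)O[Si](C)(C)C(C)(C)C | intermediate
10 | (11S)-11-(tert-butyldimethylsilyloxy)dodecanoic acid | OC(=O)CCCCCCCCC[C@H](C)O[Si](C)(C)C(C)(C)C | intermediate
11 | (11S)-11-(tert-butyldimethylsilyloxy)-1-(imidazol-1-yl)dodecan-1-one (acyl imidazole) | O=C(CCCCCCCCC[C@H](C)O[Si](C)(C)C(C)(C)C)n1ccnc1 | intermediate (not isolated)
12 | (11S)-11-(tert-butyldimethylsilyloxy)-N-methoxy-N-methyldodecanamide | CON(C)C(=O)CCCCCCCCC[C@H](C)O[Si](C)(C)C(C)(C)C | intermediate
13 | dilithium 2,4-dianion (bis-enolate) of methyl 2-ethyl-3-oxopentanoate | CC=C([O-])C(CC)=C([O-])OC.[Li+].[Li+] | intermediate (not isolated)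
14 | dilithium salt of the tetrahedral N-methoxy-N-methyl hemiaminal adduct of 13 and 12 (epimer mixture) | COC(=O)C(CC)=C([O-])C(C)C([O-])(N(C)OC)CCCCCCCCC[C@H](C)O[Si](C)(C)C(C)(C)C.[Li+].[Li+] | intermediate (not isolated)
15 | methyl (15S)-15-(tert-butyldimethylsilyloxy)-2-ethyl-4-methyl-3,5-dioxohexadecanoate (epimers at C2 and C4) | CCC(C(=O)OC)C(=O)C(C)C(=O)CCCCCCCCC[C@H](C)O[Si](C)(C)C(C)(C)C | intermediate
16 | 6-[(10S)-10-(tert-butyldimethylsilyloxy)undecyl]-3-ethyl-4-hydroxy-5-methyl-2H-pyran-2-one | CCc1c(O)c(C)c(CCCCCCCCC[C@H](C)O[Si](C)(C)C(C)(C)C)oc1=O | intermediate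
17 | 6-[(10S)-10-(tert-butyldimethylsilyloxy)undecyl]-3-ethyl-2-methoxy-5-methyl-4H-pyran-4-one | CCc1c(OC)oc(CCCCCCCCC[C@H](C)O[Si](C)(C)C(C)(C)C)c(C)c1=O | intermediate
18 | 3-ethyl-6-[(10S)-10-hydroxyundecyl]-2-methoxy-5-methyl-4H-pyran-4-one | CCc1c(OC)oc(CCCCCCCCC[C@H](C)O)c(C)c1=O | intermediate
19 | (2S)-11-(5-ethyl-6-methoxy-3-methyl-4-oxo-4H-pyran-2-yl)undecan-2-yl acetate (CNP0208032.1) | CCc1c(OC)oc(CCCCCCCCC[C@H](C)OC(C)=O)c(C)c1=O | target

**Summary**

Total step count: 11. Longest linear sequence: 10 steps (steps 2 to 11, from 3 and 4); step 1 supplies the second fragment.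

Steps most likely to fail:

Step 7. The α-branched keto ester may be only partly converted into its α,γ-dianion, the dianion may deprotonate the α-CH2 of amide 12 instead of adding to it, or adduct 14 may collapse before the quench and consume dianion by proton transfer. The fallback changes the oxidation level of the electrophile and keeps the same bond. It sets out from aldehyde 9 and keto ester 2. Dianion 13 (LiN(iPr)2, THF, −78 °C) is added to the much more electrophilic aldehyde to give the aldol adduct methyl (15S)-15-(tert-butyldimethylsilyloxy)-2-ethyl-5-hydroxy-4-methyl-3-oxohexadecanoate F1 as a diastereomer mixture. Oxidation of the secondary alcohol with Dess–Martin periodinane (NaHCO3, CH2Cl2) then gives 15, where the route is rejoined; steps 5 and 6 are no longer needed.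

Step 9. The triflic acid equivalent formed during methylation may cleave the silyl ether, after which the freed alcohol can be methylated as well. The fallback changes the order of events so that the acid-stable acetate is in place before the methylation. It sets out from 16, which is desilylated (HF·pyridine, THF) to 3-ethyl-4-hydroxy-6-[(10S)-10-hydroxyundecyl]-5-methyl-2H-pyran-2-one F2. Both hydroxyls are acetylated (Ac2O, pyridine, 4-dimethylaminopyridine) to (2S)-11-(4-acetoxy-3-ethyl-5-methyl-2-oxo-2H-pyran-6-yl)undecan-2-yl acetate F3. The enol acetate of F3, a vinylogous anhydride, is then removed selectively (MeOH, NaHCO3, 0 °C) to give (2S)-11-(3-ethyl-4-hydroxy-5-methyl-2-oxo-2H-pyran-6-yl)undecan-2-yl acetate F4. Methylation of F4 with methyl triflate as in step 9 returns to the route at 19.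

Step 2. Bromide may open the epoxide to a bromohydrin, the Grignard reagent may homocouple during its formation, and the volatile epoxide may be lost. The fallback replaces the organomagnesium by a sulfone-stabilised carbanion and sets out from 3 and 4. Bromide 3 and PhSO2Na (DMF, 60 °C) give [(dec-9-en-1-yl)sulfonyl]benzene F5. Its lithio derivative (n-BuLi, THF, −78 °C, then 4 and BF3·OEt2) opens the epoxide at CH2 to give (2S)-4-(phenylsulfonyl)tridec-12-en-2-ol F6 as a diastereomer mixture. Reductive desulfonylation (Na(Hg), Na2HPO4, MeOH) returns to the route at 6 with the S center intact.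

**Further compounds**

F1 | step 7 | methyl (15S)-15-(tert-butyldimethylsilyloxy)-2-ethyl-5-hydroxy-4-methyl-3-oxohexadecanoate | CCC(C(=O)OC)C(=O)C(C)C(O)CCCCCCCCC[C@H](C)O[Si](C)(C)C(C)(C)C
F2 | step 9 | 3-ethyl-4-hydroxy-6-[(10S)-10-hydroxyundecyl]-5-methyl-2H-pyran-2-one | CCc1c(O)c(C)c(CCCCCCCCC[C@H](C)O)oc1=O
F3 | step 9 | (2S)-11-(4-acetoxy-3-ethyl-5-methyl-2-oxo-2H-pyran-6-yl)undecan-2-yl acetate | CCc1c(OC(C)=O)c(C)c(CCCCCCCCC[C@H](C)OC(C)=O)oc1=O
F4 | step 9 | (2S)-11-(3-ethyl-4-hydroxy-5-methyl-2-oxo-2H-pyran-6-yl)undecan-2-yl acetate | CCc1c(O)c(C)c(CCCCCCCCC[C@H](C)OC(C)=O)oc1=O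
F5 | step 2 | [(dec-9-en-1-yl)sulfonyl]benzene | C=CCCCCCCCCS(=O)(=O)c1ccccc1
F6 | step 2 | (2S)-4-(phenylsulfonyl)tridec-12-en-2-ol | C=CCCCCCCCC(C[C@H](C)O)S(=O)(=O)c1ccccc1
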